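**Retrosynthetic overview**

1. Numbering: ring C1 (CH–O ester), C2 (C=O), C3/C4 (oxirane, methyl on C3), C5, C6; chain C7 (spiro-oxirane carbon, its CH2 = C14), C8 (C=O), C9=C10, C11 (OOH). The strategy rests on the vicinal pair C1–O / C6–C7(=C14) on the cyclohexane, a carbinol next to a 2-propenyl-type branch, which is what a carbonyl-ene closure forming C1–C6 leaves behind.
2. Late disconnections: C11–OOH by a Schenck ene reaction of the prenyl ketone; the C1 ester; C8–C9 by α-prenylation of the C8 epoxy aldehyde; the C7/C14 oxirane by Sharpless epoxidation of the C8 allylic alcohol; the C3/C4 oxirane by hydroxyl-directed epoxidation from a C2 carbinol.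
3. That C2 carbinol comes from the enone C2=O/C3=C4, made from the ene product by moving the C2=C3 alkene (directed epoxidation, diaxial hydration, oxidation, dehydration).
4. The only carbocycle is closed first, by enantioselective carbonyl-ene cyclization of the acyclic (2Z,6Z)-dienal 11 to cyclohexenol 12; the oxiranes follow (C7/C14, then C3/C4).
5. Dienal 11 is built from nerol by cleavage of the terminal alkene, Z-selective Still–Gennari olefination and exchange of the oxygen functions.

Key step: step 9

Remark (assumption on the chemistry): the antipode of the confined acid is taken that gives the (1R,6S)-alcohol (both are accessible from (R)- or (S)-BINOL); atom labels C1–C11 and C14 follow line 1 throughout, and "cis/trans" always refers to the ring faces.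

**Route**

Step 1
Reactants: 1 nerol
Product: 2 (2Z)-1-(tert-butyldiphenylsilyloxy)-3,7-dimethylocta-2,6-diene
Conditions: tBuPh2SiCl, imidazole, DMF, 0 °C to rt
Reagents that add atoms: tert-butyl(chloro)diphenylsilane, CC(C)(C)[Si](Cl)(c1ccccc1)c1ccccc1
Why: Imidazole-promoted silylation of the primary allylic alcohol; the acid-stable silyl ether carries the future aldehyde carbon C1 through the periodic acid and hydride steps.

Step 2
Reactants: 2 (2Z)-1-(tert-butyldiphenylsilyloxy)-3,7-dimethylocta-2,6-diene
Product: 3 (2Z)-1-(tert-butyldiphenylsilyloxy)-6,7-epoxy-3,7-dimethyloct-2-ene (racemic at C6)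
Conditions: mCPBA (1.0 equiv), NaHCO3, CH2Cl2, −20 to 0 °C
Reagents that add atoms: 3-chloroperoxybenzoic acid, OOC(=O)c1cccc(Cl)c1
Why: Prilezhaev epoxidation should go to the remote, more electron-rich trisubstituted alkene because the 2,3-alkene is deactivated inductively by the allylic silyloxy group; the new stereocentre is cut away in step 3.

Step 3
Reactants: 3 (2Z)-1-(tert-butyldiphenylsilyloxy)-6,7-epoxy-3,7-dimethyloct-2-ene
Product: 5 (4Z)-6-(tert-butyldiphenylsilyloxy)-4-methylhex-4-enal, via 6,7-diol 4 (not isolated)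
Conditions: H5IO6, THF–H2O, 0 °C
Reagents that add atoms: water, O
Why: Acid-catalysed hydration of the oxirane followed by Malaprade glycol cleavage excises acetone and leaves the Z-alkene and the silyl ether untouched.

Step 4
Reactants: 5 (4Z)-6-(tert-butyldiphenylsilyloxy)-4-methylhex-4-enal; 6 methyl 2-[bis(2,2,2-trifluoroethoxy)phosphoryl]propanoate
Product: 7 methyl (2Z,6Z)-8-(tert-butyldiphenylsilyloxy)-2,6-dimethylocta-2,6-dienoate
Conditions: KN(SiMe3)2, 18-crown-6, THF, −78 °C
Reagents that add atoms: methyl 2-[bis(2,2,2-trifluoroethoxy)phosphoryl]propanoate (6), COC(=O)C(C)P(=O)(OCC(F)(F)F)OCC(F)(F)F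
Why: Still–Gennari olefination: the electron-poor phosphonate under dissociating conditions collapses kinetically to the Z-trisubstituted enoate, which fixes the later C6=C7 geometry (ester carbon, later C8, cis to the chain; methyl, later C14, trans).

Step 5
Reactants: 7 methyl (2Z,6Z)-8-(tert-butyldiphenylsilyloxy)-2,6-dimethylocta-2,6-dienoate
Product: 8 (2Z,6Z)-8-(tert-butyldiphenylsilyloxy)-2,6-dimethylocta-2,6-dien-1-ol
Conditions: iBu2AlH (2.5 equiv), CH2Cl2, −78 °C; aq. potassium sodium tartrate
Reagents that add atoms: none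
Why: 1,2-Reduction of the enoate by the aluminium hydride gives the allylic alcohol without touching either alkene geometry.

Step 6
Reactants: 8 (2Z,6Z)-8-(tert-butyldiphenylsilyloxy)-2,6-dimethylocta-2,6-dien-1-ol
Product: 9 (2Z,6Z)-8-(tert-butyldiphenylsilyloxy)-2,6-dimethylocta-2,6-dien-1-yl pivalate
Conditions: tBuCOCl, pyridine, DMAP (cat.), CH2Cl2, 0 °C
Reagents that add atoms: pivaloyl chloride, CC(C)(C)C(=O)Cl
Why: Nucleophile-catalysed acylation; the pivalate keeps the C8 oxygen non-basic, acid-stable and its C8 hydrogens poorly hydridic for the ene step.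

Step 7
Reactants: 9 (2Z,6Z)-8-(tert-butyldiphenylsilyloxy)-2,6-dimethylocta-2,6-dien-1-yl pivalate
Product: 10 (2Z,6Z)-8-hydroxy-2,6-dimethylocta-2,6-dien-1-yl pivalate
Conditions: Bu4NF, THF, 0 °C to rt
Reagents that add atoms: none
Why: Fluoride-induced desilylation (strong Si–F bond) frees the C1 hydroxyl while the hindered pivalate stays.

Step 8
Reactants: 10 (2Z,6Z)-8-hydroxy-2,6-dimethylocta-2,6-dien-1-yl pivalate
Product: 11 (2Z,6Z)-3,7-dimethyl-8-(pivaloyloxy)octa-2,6-dienal
Conditions: activated MnO2 (excess), CH2Cl2, rt, dark; used at once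
Reagents that add atoms: none
Why: Heterogeneous allylic oxidation under neutral conditions, as in the oxidation of nerol to neral, so the 2Z geometry should be kept.

Step 9
Reactants: 11 (2Z,6Z)-3,7-dimethyl-8-(pivaloyloxy)octa-2,6-dienal
Product: 12 (1R,6S)-3-methyl-6-[3-(pivaloyloxy)prop-1-en-2-yl]cyclohex-2-en-1-ol (C1–OH and C6 branch trans)
Conditions: chiral BINOL-derived imidodiphosphorimidate Brønsted acid (confined 3,3'-aryl pocket, N-triflyl core; 2–5 mol%), CH2Cl2, −60 to −40 °C
Reagents that add atoms: none
Why: The confined acid activates the enal oxygen and the C6=C7 alkene attacks the aldehyde carbon in a concerted, asynchronous carbonyl-ene process in which C1–C6 forms while the carbonyl oxygen takes a hydrogen from the C14 methyl, leaving the C7=C14 methylene. The closest known reaction is the acid-catalysed cyclization of neral to trans-isopiperitenol, including its enantioselective version with confined chiral Brønsted acids, of which 11 is the 8-acyloxy analogue. The six-membered carbocycle closes by C1–C6 bond formation in the ene mode in which the enophile is tethered to the olefinic terminus of the ene unit (exo with respect to both the carbonyl and the alkene), through a chair in which the 2Z enal geometry holds C1 over C6. C1 and C6 are set together: the trans relationship follows from the chair with the oxygen and the C7 unit both equatorial, and the absolute sense (1R,6S) from the catalyst pocket, which selects one enantioface of the aldehyde. The step needs hydrogen transfer from C14 and not from C8: the 6Z geometry places the methyl trans to C5, next to the equatorial oxygen, while the C8 hydrogens (cis to C5 and deactivated by the pivalate) are out of reach. Ionization of the allylic alcohol product should be held back by the low temperature and the confined, weakly nucleophilic counter-anion.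

Step 10
Reactants: 12 (1R,6S)-3-methyl-6-[3-(pivaloyloxy)prop-1-en-2-yl]cyclohex-2-en-1-ol
Product: 13 2,3-epoxy-3-methyl-6-[3-(pivaloyloxy)prop-1-en-2-yl]cyclohexan-1-ol (oxirane cis to C1–OH; C6 branch trans to C1–OH)
Conditions: VO(acac)2 (2 mol%), tBuOOH (1.2 equiv), CH2Cl2, 0 °C to rt
Reagents that add atoms: tert-butyl hydroperoxide, CC(C)(C)OO
Why: Hydroxyl-directed vanadium-catalysed epoxidation delivers oxygen to the allylic C2=C3 alkene on the face of the C1 oxygen (C2 and C3 set cis to C1–OH), while the less nucleophilic, merely homoallylic C7=C14 alkene should be left alone.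

Step 11
Reactants: 13 cis-2,3-epoxy alcohol
Product: 14 C1 tert-butyldimethylsilyl ether of 13
Conditions: tBuMe2SiOTf, 2,6-lutidine, CH2Cl2, −78 °C
Reagents that add atoms: tert-butyldimethylsilyl triflate, CC(C)(C)[Si](C)(C)OS(=O)(=O)C(F)(F)F
Why: Silylation with the triflate and a hindered base at low temperature protects the hindered secondary C1 hydroxyl without opening the oxirane.

Step 12
Reactants: 14 silylated epoxide
Product: 15 1-O-silyl triol: C1–OTBS, C2–OH cis to C1–O, tertiary C3–OH trans to C2–OH (both new C–O bonds axial)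
Conditions: HClO4 (cat.), THF–H2O, 0 °C, short reaction time
Reagents that add atoms: water, O
Why: Acid-catalysed hydration of the trisubstituted oxirane: water attacks the tertiary C3 from the face opposite the oxirane (Fürst–Plattner trans-diaxial opening, in line with the Markovnikov preference), inverting C3 and giving the diaxial diol.

Step 13
Reactants: 15 diaxial diol
Product: 16 α-ketol: C1–OTBS, C2 ketone, tertiary C3–OH (axial, trans to C1–O)
Conditions: (COCl)2, DMSO, CH2Cl2, −78 °C; Et3N, −78 to −20 °C
Reagents that add atoms: none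
Why: Swern oxidation converts the secondary C2 carbinol to the ketone, cannot touch the tertiary C3 carbinol, and avoids glycol cleavage.

Step 14
Reactants: 16 tertiary α-ketol
Product: 17 enone: C1–OTBS, C2=O, C3(CH3)=C4, C6 branch with C8–OPiv (C1–O and C6 branch trans)
Conditions: SOCl2, pyridine, CH2Cl2, −20 to 0 °C
Reagents that add atoms: none
Why: Dehydration of the tertiary α-ketol through its chlorosulfite: the axial C3 leaving group is antiperiplanar to the axial C4–H, so base-induced E2 elimination should give the conjugated endocyclic C3=C4 enone.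

Step 15
Reactants: 17 enone pivalate
Product: 18 diol: C1–OTBS, C2–OH (trans to C1–O, cis to the C6 branch), C3=C4, C7=C14, primary C8–OH
Conditions: LiAlH4, Et2O, −78 to 0 °C; aq. potassium sodium tartrate
Reagents that add atoms: none
Why: LiAlH4 reduces the enone 1,2 by axial hydride attack (as carvone gives cis-carveol), placing the new C2 hydroxyl equatorial, and in the same operation cleaves the pivalate reductively.

Step 16
Reactants: 18 bis-allylic diol
Product: 19 C7/C14 oxirane (C7 S) with primary C8–OH; ring allylic alcohol unchanged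
Conditions: Ti(OiPr)4 (20 mol%), (+)-diethyl (2R,3R)-tartrate [natural L-(+) series] (24 mol%), tBuOOH (anhydrous), 4 Å molecular sieves, CH2Cl2, −20 °C
Reagents that add atoms: tert-butyl hydroperoxide, CC(C)(C)OO
Why: Katsuki–Sharpless asymmetric epoxidation of the primary 2-substituted allylic alcohol: the tartrate (the sense that converts 2-methylprop-2-en-1-ol into (S)-2-methylglycidol) should override the C6 centre and set C7, while the ring cyclohexenol reacts far more slowly under titanium–tartrate conditions.

Step 17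
Reactants: 19 epoxy diol
Product: 20 bis-epoxy diol: C3/C4 oxirane cis to C2–OH (cis to the C6 branch, trans to C1–OTBS)
Conditions: VO(acac)2 (3 mol%), tBuOOH, CH2Cl2, 0 °C to rt
Reagents that add atoms: tert-butyl hydroperoxide, CC(C)(C)OO
Why: Hydroxyl-directed vanadium-catalysed epoxidation of the cyclic allylic alcohol delivers oxygen to C3=C4 cis to the C2 hydroxyl, setting C3 and C4; no other alkene remains.

Step 18
Reactants: 20 bis-epoxy diol
Product: 21 keto aldehyde: C2 ketone, C8 aldehyde, both oxiranes, C1–OTBS
Conditions: (COCl)2, DMSO, CH2Cl2, −78 °C; Et3N, −78 to −20 °C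
Reagents that add atoms: none
Why: Swern oxidation activates both hydroxyls before base is added, so the C8 carbinol gives the non-enolizable epoxy aldehyde and the C2 carbinol the epoxy ketone without the lactol-to-lactone over-oxidation a stepwise oxidant could cause.

Step 19
Reactants: 21 keto aldehyde; 22 prenyl chloride (1-chloro-3-methylbut-2-ene)
Product: 23 C8 carbinol (mixture of C8 epimers) carrying the prenyl group on C8; ring ketone intact
Conditions: prenylbarium chloride [from 22 and Ba, made from BaI2 + 2 lithium biphenylide, THF, −78 °C] (1.2 equiv), THF, −78 °C; aq. NH4Cl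
Reagents that add atoms: prenyl chloride (22), CC(C)=CCCl
Why: Allylic barium reagents add to carbonyls at the less substituted α-terminus with the alkene position retained, and at −78 °C the aldehyde should react well ahead of the hindered ring ketone; the C8 configuration is lost in step 20.

Step 20
Reactants: 23 C8 carbinol
Product: 24 diketone: C1–OTBS, C2=O, C3/C4 oxirane, C7/C14 oxirane, C8=O, prenyl
Conditions: Dess–Martin periodinane, NaHCO3, CH2Cl2, 0 °C to rt
Reagents that add atoms: none
Why: Dess–Martin oxidation under bicarbonate buffer converts the C8 carbinol to the ketone without moving the β,γ-alkene into conjugation or disturbing the oxiranes.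

Step 21
Reactants: 24 silylated diketone
Product: 25 α-hydroxy ketone (free C1–OH)
Conditions: HF·pyridine, pyridine, THF, 0 °C
Reagents that add atoms: none
Why: Buffered fluoride desilylation under mildly acidic conditions frees the C1 hydroxyl and avoids the base that could epimerize C1 or conjugate the β,γ-enone.

Step 22
Reactants: 25 α-hydroxy ketone; 26 isovaleric anhydride
Product: 27 C1 isovalerate of the prenyl diketone
Conditions: DMAP (cat.), pyridine, CH2Cl2, 0 °C
Reagents that add atoms: isovaleric anhydride (26), CC(C)CC(=O)OC(=O)CC(C)C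
Why: DMAP-catalysed acylation of the α-ketol with the anhydride installs the ester; C1 keeps its equatorial, thermodynamically preferred configuration trans to the C6 branch.

Step 23
Reactants: 27 prenyl ketone
Product: 28 CNP0131119.1 (route numbering: 1S,3S,4S,6R,7R; C9=C10 E)
Conditions: O2, visible light, tetraphenylporphyrin (cat.), CH2Cl2, −20 to 0 °C
Reagents that add atoms: dioxygen, O=O
Why: Schenck ene reaction: singlet oxygen attacks the only electron-rich alkene and, by removing a C9 hydrogen, bonds to C11 and shifts the alkene to C9=C10 (E, conjugated with C8=O), giving the tertiary allylic hydroperoxide.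

**Compound list**

1 | nerol, (2Z)-3,7-dimethylocta-2,6-dien-1-ol | CC(C)=CCC/C(C)=C\CO | starting material
2 | (2Z)-1-(tert-butyldiphenylsilyloxy)-3,7-dimethylocta-2,6-diene | CC(C)=CCC/C(C)=C\CO[Si](c1ccccc1)(c1ccccc1)C(C)(C)C | intermediate
3 | (2Z)-1-(tert-butyldiphenylsilyloxy)-6,7-epoxy-3,7-dimethyloct-2-ene (racemic) | CC1(C)OC1CC/C(C)=C\CO[Si](c1ccccc1)(c1ccccc1)C(C)(C)C | intermediate
4 | (6Z)-8-(tert-butyldiphenylsilyloxy)-2,6-dimethyloct-6-ene-2,3-diol (racemic, not isolated) | CC(C)(O)C(O)CC/C(C)=C\CO[Si](c1ccccc1)(c1ccccc1)C(C)(C)C | intermediate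
5 | (4Z)-6-(tert-butyldiphenylsilyloxy)-4-methylhex-4-enal | O=CCC/C(C)=C\CO[Si](c1ccccc1)(c1ccccc1)C(C)(C)C | intermediate
6 | methyl 2-[bis(2,2,2-trifluoroethoxy)phosphoryl]propanoate | COC(=O)C(C)P(=O)(OCC(F)(F)F)OCC(F)(F)F | starting material
7 | methyl (2Z,6Z)-8-(tert-butyldiphenylsilyloxy)-2,6-dimethylocta-2,6-dienoate | COC(=O)/C(C)=C\CC/C(C)=C\CO[Si](c1ccccc1)(c1ccccc1)C(C)(C)C | intermediate
8 | (2Z,6Z)-8-(tert-butyldiphenylsilyloxy)-2,6-dimethylocta-2,6-dien-1-ol | OC/C(C)=C\CC/C(C)=C\CO[Si](c1ccccc1)(c1ccccc1)C(C)(C)C | intermediate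
9 | (2Z,6Z)-8-(tert-butyldiphenylsilyloxy)-2,6-dimethylocta-2,6-dien-1-yl pivalate | CC(C)(C)C(=O)OC/C(C)=C\CC/C(C)=C\CO[Si](c1ccccc1)(c1ccccc1)C(C)(C)C | intermediate
10 | (2Z,6Z)-8-hydroxy-2,6-dimethylocta-2,6-dien-1-yl pivalate | CC(C)(C)C(=O)OC/C(C)=C\CC/C(C)=C\CO | intermediate
11 | (2Z,6Z)-3,7-dimethyl-8-(pivaloyloxy)octa-2,6-dienal | O=C/C=C(/C)CC/C=C(/C)COC(=O)C(C)(C)C | intermediate
12 | (1R,6S)-3-methyl-6-[3-(pivaloyloxy)prop-1-en-2-yl]cyclohex-2-en-1-ol (trans) | O[C@@H]1C=C(C)CC[C@H]1C(=C)COC(=O)C(C)(C)C | intermediate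
13 | 2,3-epoxide of 12, oxirane cis to C1–OH | O[C@@H]1[C@@H]2O[C@]2(C)CC[C@H]1C(=C)COC(=O)C(C)(C)C | intermediate
14 | C1 tert-butyldimethylsilyl ether of 13 | CC(C)(C)[Si](C)(C)O[C@@H]1[C@@H]2O[C@]2(C)CC[C@H]1C(=C)COC(=O)C(C)(C)C | intermediate
15 | diaxial diol: C1–OTBS, C2–OH cis to C1–O, C3–OH trans to C2–OH | CC(C)(C)[Si](C)(C)O[C@@H]1[C@H](O)[C@@](C)(O)CC[C@H]1C(=C)COC(=O)C(C)(C)C | intermediate
16 | α-ketol: C2 ketone, tertiary C3–OH | CC(C)(C)[Si](C)(C)O[C@@H]1C(=O)[C@@](C)(O)CC[C@H]1C(=C)COC(=O)C(C)(C)C | intermediate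
17 | enone: C1–OTBS, C2=O, C3=C4, C8–OPiv | CC(C)(C)[Si](C)(C)O[C@@H]1C(=O)C(C)=CC[C@H]1C(=C)COC(=O)C(C)(C)C | intermediate
18 | diol: C2–OH trans to C1–OTBS, C3=C4, C7=C14, C8–OH | CC(C)(C)[Si](C)(C)O[C@@H]1[C@@H](O)C(C)=CC[C@H]1C(=C)CO | intermediate
19 | C7/C14 oxirane (C7 S), C8–OH, ring allylic alcohol | CC(C)(C)[Si](C)(C)O[C@@H]1[C@@H](O)C(C)=CC[C@H]1[C@]1(CO)CO1 | intermediate
20 | bis-epoxy diol: C3/C4 oxirane cis to C2–OH | CC(C)(C)[Si](C)(C)O[C@@H]1[C@@H](O)[C@@]2(C)O[C@H]2C[C@H]1[C@]1(CO)CO1 | intermediate
21 | keto aldehyde: C2=O, C8 aldehyde | CC(C)(C)[Si](C)(C)O[C@@H]1C(=O)[C@@]2(C)O[C@H]2C[C@H]1[C@]1(C=O)CO1 | intermediate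
22 | prenyl chloride, 1-chloro-3-methylbut-2-ene | CC(C)=CCCl | starting material
23 | C8 carbinol with prenyl group (C8 epimers) | CC(C)(C)[Si](C)(C)O[C@@H]1C(=O)[C@@]2(C)O[C@H]2C[C@H]1[C@]1(C(O)CC=C(C)C)CO1 | intermediate
24 | silylated diketone (C2=O, C8=O, prenyl) | CC(C)(C)[Si](C)(C)O[C@@H]1C(=O)[C@@]2(C)O[C@H]2C[C@H]1[C@]1(C(=O)CC=C(C)C)CO1 | intermediate
25 | α-hydroxy diketone (free C1–OH) | O[C@@H]1C(=O)[C@@]2(C)O[C@H]2C[C@H]1[C@]1(C(=O)CC=C(C)C)CO1 | intermediate
26 | isovaleric anhydride | CC(C)CC(=O)OC(=O)CC(C)C | starting material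
27 | C1 isovalerate, prenyl ketone | CC(C)CC(=O)O[C@@H]1C(=O)[C@@]2(C)O[C@H]2C[C@H]1[C@]1(C(=O)CC=C(C)C)CO1 | intermediate
28 | CNP0131119.1 | CC(C)CC(=O)O[C@@H]1C(=O)[C@@]2(C)O[C@H]2C[C@H]1[C@]1(C(=O)/C=C/C(C)(C)OO)CO1 | target

**Step count and risks**

Total: 23 steps. Longest linear sequence: 23 steps, from nerol 1 to 28 (6, 22 and 26 are bought).

Steps most likely to fail:

Step 9. The enantio- and trans-selectivity may erode if the closure turns stepwise (Prins-type ionization at C7, which the neighbouring pivalate can intercept), the acyloxy-substituted alkene may react sluggishly, and the allylic alcohol product may lose water under the acid. In that case 11 would be cyclized with stoichiometric Me2AlCl (CH2Cl2, −78 °C), an achiral Lewis-acid carbonyl-ene reaction, to racemic trans-3-methyl-6-[3-(pivaloyloxy)prop-1-en-2-yl]cyclohex-2-en-1-ol F1. Lipase-mediated kinetic resolution (Candida antarctica lipase B, vinyl acetate, hexane) should, by the usual size rule for secondary alcohols, acylate the (1R)-enantiomer to the (1R,6S)-acetate F2, which is separated from the unreacted (1S,6R)-alcohol. K2CO3 in methanol would then cleave the acetate beside the pivalate and return to the route at 12.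

Step 23. Hydrogen abstraction may not be regioselective: the Z-methyl competes with C9, which would give the secondary C10 hydroperoxide carrying an isopropenyl group. The fallback sets out from 27 and installs the peroxide by radical chemistry. Dimethyldioxirane (acetone, −20 °C) epoxidizes the prenyl alkene to the 10,11-epoxide F3. A catalytic amine base (Et3N, CH2Cl2) opens this β,γ-epoxy ketone to the (E)-γ-hydroxy enone F4. Burgess reagent (toluene, 50 °C) dehydrates the tertiary alcohol to the (E)-dienone F5. Cobalt-catalysed silylperoxidation of the diene terminus (Co(acac)2, O2, Et3SiH, 1,2-dichloroethane, rt), by hydrogen-atom transfer to the terminal CH2 and oxygen capture at C11, gives the triethylsilyl peroxide F6. HF·pyridine removes the silyl group and the route is rejoined at 28.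

Step 19. The barium reagent may attack through its γ-terminus (reverse-prenyl carbinol), may add to or enolize the ring ketone, or may undergo Wurtz coupling while it is formed. The fallback sets out from 21. An indium-mediated Barbier allylation (allyl bromide, In, THF–H2O), which is selective for aldehydes over ketones and has no regiochemical ambiguity, gives the homoallylic alcohol F7. Cross-metathesis with 2-methylbut-2-ene (as solvent; second-generation Grubbs catalyst RuCl2(=CHPh)(H2IMes)(PCy3)) converts the allyl into the prenyl group and rejoins the route at 23.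

Further compounds
F1 | step 9 | racemic trans-3-methyl-6-[3-(pivaloyloxy)prop-1-en-2-yl]cyclohex-2-en-1-ol | OC1C=C(C)CCC1C(=C)COC(=O)C(C)(C)C
F2 | step 9 | (1R,6S)-3-methyl-6-[3-(pivaloyloxy)prop-1-en-2-yl]cyclohex-2-en-1-yl acetate | CC(=O)O[C@@H]1C=C(C)CC[C@H]1C(=C)COC(=O)C(C)(C)C
F3 | step 23 | 10,11-epoxide of 27 (C10 epimers) | CC(C)CC(=O)O[C@@H]1C(=O)[C@@]2(C)O[C@H]2C[C@H]1[C@]1(C(=O)CC3OC3(C)C)CO1
F4 | step 23 | (E)-11-hydroxy-9-en-8-one (tertiary allylic alcohol) | CC(C)CC(=O)O[C@@H]1C(=O)[C@@]2(C)O[C@H]2C[C@H]1[C@]1(C(=O)/C=C/C(C)(C)O)CO1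
F5 | step 23 | (E)-dienone with isopropenyl terminus | CC(C)CC(=O)O[C@@H]1C(=O)[C@@]2(C)O[C@H]2C[C@H]1[C@]1(C(=O)/C=C/C(C)=C)CO1
F6 | step 23 | C11 triethylsilyl peroxide of 28 | CC(C)CC(=O)O[C@@H]1C(=O)[C@@]2(C)O[C@H]2C[C@H]1[C@]1(C(=O)/C=C/C(C)(C)OO[Si](CC)(CC)CC)CO1
F7 | step 19 | C8 homoallylic alcohol (allyl adduct of 21, C8 epimers) | CC(C)(C)[Si](C)(C)O[C@@H]1C(=O)[C@@]2(C)O[C@H]2C[C@H]1[C@]1(C(O)CC=C)CO1
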